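I had to decide whether to stop the next flask at 2.0 h (zeta) or leave it until 4.0 h (eta). Charge and temperature stayed as planned, so the question was whether the extra time pays more than 2 percentage points.

in all of them: starting material 0.010 M
- violet: second substrate 1.1 equiv; precatalyst 0.07 mol%; temperature 25 °C; run made earlier
- green: second substrate 1.1 equiv; precatalyst 0.11 mol%; temperature 36 °C; run made earlier
- zeta: second substrate 1.10 equiv; precatalyst 0.05 mol%; temperature 30 °C; time 2.0 h
- eta: second substrate 1.10 equiv; precatalyst 0.05 mol%; temperature 30 °C; time 4.0 h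

| run | time / h | target / % | starting material / % |
|---|---|---|---|
| violet | 0.417 | 2.8 | 97.9 |
| violet | 0.833 | 6.3 | 94.2 |
| violet | 1.33 | 10.0 | 90.3 |
| violet | 1.50 | 11.5 | 88.6 |
| violet | 2.00 | 15.4 | 84.7 |
| violet | 2.50 | 19.5 | 80.7 |
| green | 0.417 | 7.3 | 92.3 |
| green | 0.833 | 17.4 | 82.5 |
| green | 1.33 | 28.3 | 72.2 |
| green | 1.50 | 31.3 | 68.5 |
| green | 2.00 | 40.5 | 58.9 |
| green | 2.50 | 48.4 | 51.8 |

(readings scatter by 0.5 percentage points)

- the winner by amount of target, in percent of the starting material charged; "neither" if no more than 2 percentage points parts them (zeta / eta / neither)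
- how much target is there at the end, in percent of the starting material charged: zeta
- how much target is there at the end, in percent of the starting material charged: eta



I took one number from each earlier run: the mean rate constant, which is the logarithm of starting material charged over starting material left at the last reading, divided by the time. Any wait at the start stays inside that mean. Violet gave 0.0858 h⁻¹ and green gave 0.263 h⁻¹.

Per unit of precatalyst, green ran 1.95 times as fast as violet. I assumed the rate follows the loading and interpolated the logarithm in temperature. That gave 0.0830 h⁻¹ as the mean rate constant of the planned charge.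

So I expected 15.3% target in zeta and 28.3% in eta. Was the mean safe? Green's stood at 0.265 h⁻¹ at 2.00 h, close to the value from its last reading, and green had reached 48.2% conversion by that reading, more than I expected in eta. The gap of 13 points exceeds the margin, so I chose to leave the flask.

The forecast named eta, with 16% for zeta and 30% for eta, and warned that “loading and temperature were varied together”. My eta figure is lower.

The flasks gave 15.2% in zeta and 29.5% in eta, so eta won.

    free enzyme → unfolded enzyme (k = 0.00170 h⁻¹, Ea = 252 kJ mol⁻¹)
    starting material + free enzyme ⇌ first complex (K = 40.0 M⁻¹, k = 5.80 × 10⁶ M⁻¹ h⁻¹, Ea = 40.0 kJ mol⁻¹, ΔH = −36.0 kJ mol⁻¹)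
    first complex → loaded enzyme + first product (k = 620 h⁻¹, Ea = 66.0 kJ mol⁻¹)
    second substrate + loaded enzyme ⇌ second complex (K = 430 M⁻¹, k = 5.80 × 10⁶ M⁻¹ h⁻¹, Ea = 41.0 kJ mol⁻¹, ΔH = 10.0 kJ mol⁻¹)
    second complex → free enzyme + target (k = 11000 h⁻¹, Ea = 77.0 kJ mol⁻¹)
    second substrate + precatalyst → free enzyme + spent reagent (k = 690 M⁻¹ h⁻¹, Ea = 59.0 kJ mol⁻¹)
    (constants at 30 °C)

Time makes that gap: eta read at 2.0 h holds 15.2%, against 29.5% at 4.0 h. In eta, the second stretch of 2.0 h added 14 points.

For the eta flask left until 6.0 h, 0.0830 h⁻¹ gives 39.2% target. The flask held 41.8%.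

Readings and results were computed for an exercise, and the scatter is random.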